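## Retrosynthetic overview

1. The strategy rests on ring A, a hexasubstituted benzene (C4a acyl, C5–OH, C6–Me, C7–OMe, C8–Me, C8a–O1). C5 is read as a ketene carbonyl carbon, C6 and C7 as the two carbons of 1-methoxypropyne, C8 with its methyl as a diazo carbon, and C8a=C4a as the C6=C5 alkene of a dihydropyranone (ring C).
2. Last disconnection: the methoxy-para-quinone ring B comes from a 3'-hydroxy-4'-methoxyphenyl group (oxygen introduced at C6', para to the phenol), which comes from its benzyl ether.
3. Key disconnection: ring A comes from (S)-2-aryl-6-(2-diazopropanoyl)-2,3-dihydropyran-4-one and 1-methoxypropyne (bonds C8–C8a, C5–C6, C7–C8, C4a–C5).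
4. The diazoketone comes from the pyranone-6-carboxylic acid and diazoethane. Ring C comes from cyclodehydration of a δ-hydroxy-2,4-dioxo acid, made from a β-silyloxy methyl ketone and diethyl oxalate. C2 comes from asymmetric allylboration of O-benzylisovanillin.
5. Ring order: ring B is bought as an arene, ring C is closed next, ring A is closed last, and ring B is then oxidised to the quinone.

Key step: step 9

Assumption: C2 of the target is S (O1 > C1' > C3 > H), flavanone numbering is used for all ring positions, and 1,3-dicarbonyl compounds are written as keto tautomers.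

## Route

Step 1
Reactants: 1 chloroacetaldehyde dimethyl acetal
Product: 3 1-methoxypropyne, via sodium methoxyacetylide 2 (not isolated)
Conditions: NaNH2 (3.1 equiv.), liq. NH3, −33 °C; MeI (1.0 equiv.), −78 → −33 °C; H2O work-up, distillation
Reagents that add atoms: iodomethane, CI; sodium amide, [Na+].[NH2-] (sodium of 2 only)
Why: Two amide-induced eliminations (loss of MeOH and of HCl) followed by deprotonation give the metallated alkynyl ether, whose acetylide carbon is methylated in an SN2 step, which is the standard preparation of 1-alkoxyalk-1-ynes.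

Step 2
Reactants: 4 N-ethyl-N-nitrosourea
Product: 5 diazoethane
Conditions: 40% aq. KOH, Et2O, −10 → 0 °C; ether layer decanted, dried over KOH pellets, titrated and used at once
Reagents that add atoms: none
Why: Base-induced fragmentation of an N-alkyl-N-nitrosourea is the standard generation of a diazoalkane and delivers the reagent as a dry, acid-free ethereal solution.

Step 3
Reactants: 6 3-(benzyloxy)-4-methoxybenzaldehyde (O-benzylisovanillin)
Product: 8 (S)-1-[3-(benzyloxy)-4-methoxyphenyl]but-3-en-1-ol, via borinate ester 7 (not isolated)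
Conditions: (−)-Ipc2B(allyl) (1 M in pentane, 1.2 equiv.), Et2O, −78 °C; then 3 M NaOH, 30% H2O2, 0 °C → rt
Reagents that add atoms: (−)-B-allyldiisopinocampheylborane, C=CCB([C@@H]1C[C@@H]2C[C@H]([C@H]1C)C2(C)C)[C@@H]1C[C@@H]2C[C@H]([C@H]1C)C2(C)C
Why: Brown asymmetric allylboration runs through a closed chair transition state in which the reagent derived from (+)-α-pinene delivers allyl to the Si face of the aryl aldehyde, which sets the carbinol carbon (the later C2) as S, and the oxidative work-up frees the alcohol.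

Step 4
Reactants: 8 (S)-1-[3-(benzyloxy)-4-methoxyphenyl]but-3-en-1-ol
Product: 9 (S)-{1-[3-(benzyloxy)-4-methoxyphenyl]but-3-en-1-yloxy}(tert-butyl)dimethylsilane
Conditions: TBSCl, imidazole, DMF, rt
Reagents that add atoms: tert-butyldimethylsilyl chloride, CC(C)(C)[Si](C)(C)Cl
Why: Standard imidazole-promoted silylation masks the benzylic hydroxyl so that neither retro-aldol cleavage nor alkoxide chemistry can interfere with the enolate step to come.

Step 5
Reactants: 9 (S)-{1-[3-(benzyloxy)-4-methoxyphenyl]but-3-en-1-yloxy}(tert-butyl)dimethylsilane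
Product: 10 (S)-4-[3-(benzyloxy)-4-methoxyphenyl]-4-[(tert-butyldimethylsilyl)oxy]butan-2-one
Conditions: PdCl2 (10 mol%), CuCl (1 equiv.), O2 (1 atm), DMF/H2O 7:1, rt
Reagents that add atoms: water, O
Why: Tsuji–Wacker oxidation of a terminal alkene gives the methyl ketone by Markovnikov hydroxypalladation and leaves the silyl ether, the benzyl ether and the stereocentre untouched.

Step 6
Reactants: 10 (S)-4-[3-(benzyloxy)-4-methoxyphenyl]-4-[(tert-butyldimethylsilyl)oxy]butan-2-one, 11 diethyl oxalate
Product: 13 (S)-6-[3-(benzyloxy)-4-methoxyphenyl]-6-[(tert-butyldimethylsilyl)oxy]-2,4-dioxohexanoic acid, via ethyl diketoester 12 (not isolated)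
Conditions: LiN(SiMe3)2 (1.1 equiv.), THF, −78 °C; 11 (2 equiv.), −78 → 0 °C; then LiOH (5 equiv.), H2O/THF, 0 °C → rt; 1 M HCl to pH 3, 0 °C
Reagents that add atoms: lithium hydroxide, [Li+].[OH-]
Why: Crossed Claisen condensation of the kinetic methyl-side enolate with non-enolisable diethyl oxalate is driven by the chelated diketoester enolate, and that same enolate shuts off β-elimination while LiOH saponifies the activated α-keto ester, so the only basic hydrolysis of the route is finished before the base-labile ring C exists.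

Step 7
Reactants: 13 (S)-6-[3-(benzyloxy)-4-methoxyphenyl]-6-[(tert-butyldimethylsilyl)oxy]-2,4-dioxohexanoic acid
Product: 15 (S)-2-[3-(benzyloxy)-4-methoxyphenyl]-4-oxo-3,4-dihydro-2H-pyran-6-carboxylic acid, via hydroxy diketo acid 14 (not isolated)
Conditions: HF·pyridine, pyridine, THF, 0 °C → rt; extractive work-up at pH 3; then TFA (5 equiv.), CH2Cl2, 0 °C, short contact
Reagents that add atoms: none
Why: Fluoride cleaves only the Si–O bond, the freed hydroxyl adds to the α-keto acid carbonyl as a six-membered hemiketal, and brief cold acid dehydrates it to the vinylogous ester (the usual cyclodehydration of δ-hydroxy-1,3-diketones, as also used on aldol adducts of electron-rich aryl aldehydes), with retention because the benzylic C–O bond is never broken.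

Step 8
Reactants: 15 (S)-2-[3-(benzyloxy)-4-methoxyphenyl]-4-oxo-3,4-dihydro-2H-pyran-6-carboxylic acid, 5 diazoethane
Product: 17 (S)-2-[3-(benzyloxy)-4-methoxyphenyl]-6-(2-diazopropanoyl)-2,3-dihydro-4H-pyran-4-one, via acid chloride 16 (not isolated)
Conditions: 1-chloro-N,N,2-trimethylprop-1-en-1-amine (1.1 equiv.), CH2Cl2, 0 °C; solution added to 5 (2.5 equiv.), Et2O, −78 → −20 °C; excess 5 purged with N2
Reagents that add atoms: 1-chloro-N,N,2-trimethylprop-1-en-1-amine, CC(C)=C(Cl)N(C)C (chlorine of 16 only)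
Why: This is the acylation of a diazoalkane by an acid chloride (first stage of the Arndt–Eistert sequence), in which the α-chloroenamine forms the chloride without acid or base, one equivalent of diazoethane is acylated at carbon and a second removes the proton, and the low temperature keeps the slower dipolar cycloaddition to the C5=C6 alkene in the background.

Step 9
Reactants: 17 (S)-2-[3-(benzyloxy)-4-methoxyphenyl]-6-(2-diazopropanoyl)-2,3-dihydro-4H-pyran-4-one, 3 1-methoxypropyne
Product: 22 (S)-2-[3-(benzyloxy)-4-methoxyphenyl]-5-hydroxy-7-methoxy-6,8-dimethylchroman-4-one, via vinylketene 18 (not isolated), via vinylcyclobutenone 19 (not isolated), via dienylketene 20 (not isolated), via cyclohexadienone 21 (not isolated)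
Conditions: 3 (3 equiv.), hν (365 nm), dry degassed ClCH2CH2Cl, 20 °C; then 80 °C in the dark
Reagents that add atoms: none
Why: Light expels N2 from 17 while the ring carbon C8a (pyranone C6) shifts from the acyl carbon to the diazo carbon (Wolff rearrangement), the C=C of the resulting methyl(vinyl)ketene 18 adds alkyne 3 in a [2+2] cycloaddition, cyclobutenone 19 opens in a reversible 4π electrocyclic reaction (light or 80 °C) to dienylketene 20, and 20 closes to dienone 21, whose C4a–H lies between two carbonyl groups and enolises at once to the phenol. The closest known reaction is the diazoketone variant of the Danheiser benzannulation, established for α,β-unsaturated, aryl and heteroaryl diazoketones with alkynyl ethers including 1-methoxypropyne, so this is a known cascade on a new substrate. Ring A is closed by the 6π electrocyclisation that forms C4a–C5, after C8–C8a (1,2-shift) and C5–C6 plus C7–C8 (cycloaddition) are in place, and the push–pull alkene makes C4a a good partner for the electrophilic ketene carbon. No lasting stereocentre is created, since the quaternary carbon of 19 and C4a of 21 both become sp2, and C2 is a spectator because the medium holds neither acid nor base. The step needs one orientation in the [2+2] addition, and the polarised triple bond secures it, because the oxygen-free, methyl-bearing carbon of 3 is the nucleophilic end and bonds to the ketene carbonyl carbon, which puts C7–OMe meta to C5–OH with the methyl groups at C6 and C8. Side channels are limited by the substrate itself, as ketene and C4=O stand trans across C8a=C4a so no α-pyrone can form, 365 nm light is absorbed by the diazoketone and not by 3, a methyl alkynyl ether has no retro-ene path at 80 °C, and the chelated, flanked C5–OH of 22 is a poor trap for ketene 18.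

Step 10
Reactants: 22 (S)-2-[3-(benzyloxy)-4-methoxyphenyl]-5-hydroxy-7-methoxy-6,8-dimethylchroman-4-one
Product: 23 (S)-5-hydroxy-2-(3-hydroxy-4-methoxyphenyl)-7-methoxy-6,8-dimethylchroman-4-one
Conditions: H2 (1 atm), 10% Pd/C, EtOAc, rt, stopped at full conversion
Reagents that add atoms: none
Why: Catalytic hydrogenolysis of a benzyl aryl ether at 1 atm in a neutral solvent is much faster than cleavage of the C2–O1 bond or reduction of the chelated aryl ketone, as is usual for benzyl-protected flavanones.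

Step 11
Reactants: 23 (S)-5-hydroxy-2-(3-hydroxy-4-methoxyphenyl)-7-methoxy-6,8-dimethylchroman-4-one
Product: 24 (S)-2-(5-hydroxy-7-methoxy-6,8-dimethyl-4-oxochroman-2-yl)-5-methoxycyclohexa-2,5-diene-1,4-dione (target)
Conditions: (KSO3)2NO (2.5 equiv.), aq. KH2PO4 buffer, acetone, 0 °C → rt
Reagents that add atoms: dipotassium nitrosodisulfonate, [K+].[K+].[O]N(S(=O)(=O)[O-])S(=O)(=O)[O-]
Why: In this Teuber oxidation the nitroxyl radical abstracts the hydrogen of the unchelated 3'-OH, a second equivalent couples at the free para carbon C6' and collapse gives the para-quinone with OMe next to the C3' carbonyl, while the C5–OH is tied to C4=O by a hydrogen bond on a ring with no free position and the buffered medium leaves C2 alone.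

## Compound list

1 | chloroacetaldehyde dimethyl acetal (2-chloro-1,1-dimethoxyethane) | COC(CCl)OC | starting material
2 | sodium methoxyacetylide | COC#[C-].[Na+] | intermediate
3 | 1-methoxypropyne | COC#CC | intermediate
4 | N-ethyl-N-nitrosourea | CCN(N=O)C(N)=O | starting material
5 | diazoethane | CC=[N+]=[N-] | intermediate
6 | 3-(benzyloxy)-4-methoxybenzaldehyde | COc1ccc(C=O)cc1OCc1ccccc1 | starting material
7 | (S)-1-[3-(benzyloxy)-4-methoxyphenyl]but-3-enyl diisopinocampheylborinate | COc1ccc(cc1OCc1ccccc1)[C@@H](OB([C@@H]1C[C@@H]2C[C@H]([C@H]1C)C2(C)C)[C@@H]1C[C@@H]2C[C@H]([C@H]1C)C2(C)C)CC=C | intermediate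
8 | (S)-1-[3-(benzyloxy)-4-methoxyphenyl]but-3-en-1-ol | COc1ccc(cc1OCc1ccccc1)[C@@H](O)CC=C | intermediate
9 | (S)-{1-[3-(benzyloxy)-4-methoxyphenyl]but-3-en-1-yloxy}(tert-butyl)dimethylsilane | COc1ccc(cc1OCc1ccccc1)[C@@H](O[Si](C)(C)C(C)(C)C)CC=C | intermediate
10 | (S)-4-[3-(benzyloxy)-4-methoxyphenyl]-4-[(tert-butyldimethylsilyl)oxy]butan-2-one | COc1ccc(cc1OCc1ccccc1)[C@@H](O[Si](C)(C)C(C)(C)C)CC(C)=O | intermediate
11 | diethyl oxalate | CCOC(=O)C(=O)OCC | starting material
12 | ethyl (S)-6-[3-(benzyloxy)-4-methoxyphenyl]-6-[(tert-butyldimethylsilyl)oxy]-2,4-dioxohexanoate (present as its lithium enolate) | COc1ccc(cc1OCc1ccccc1)[C@@H](O[Si](C)(C)C(C)(C)C)CC(=O)CC(=O)C(=O)OCC | intermediate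
13 | (S)-6-[3-(benzyloxy)-4-methoxyphenyl]-6-[(tert-butyldimethylsilyl)oxy]-2,4-dioxohexanoic acid | COc1ccc(cc1OCc1ccccc1)[C@@H](O[Si](C)(C)C(C)(C)C)CC(=O)CC(=O)C(=O)O | intermediate
14 | (S)-6-[3-(benzyloxy)-4-methoxyphenyl]-6-hydroxy-2,4-dioxohexanoic acid (in equilibrium with its cyclic hemiketal) | COc1ccc(cc1OCc1ccccc1)[C@@H](O)CC(=O)CC(=O)C(=O)O | intermediate
15 | (S)-2-[3-(benzyloxy)-4-methoxyphenyl]-4-oxo-3,4-dihydro-2H-pyran-6-carboxylic acid | COc1ccc(cc1OCc1ccccc1)[C@@H]2CC(=O)C=C(O2)C(=O)O | intermediate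
16 | (S)-2-[3-(benzyloxy)-4-methoxyphenyl]-4-oxo-3,4-dihydro-2H-pyran-6-carbonyl chloride | COc1ccc(cc1OCc1ccccc1)[C@@H]2CC(=O)C=C(O2)C(=O)Cl | intermediate
17 | (S)-2-[3-(benzyloxy)-4-methoxyphenyl]-6-(2-diazopropanoyl)-2,3-dihydro-4H-pyran-4-one | COc1ccc(cc1OCc1ccccc1)[C@@H]2CC(=O)C=C(O2)C(=O)C(C)=[N+]=[N-] | intermediate
18 | (S)-2-[3-(benzyloxy)-4-methoxyphenyl]-6-(1-oxoprop-1-en-2-yl)-2,3-dihydro-4H-pyran-4-one (methyl(vinyl)ketene) | COc1ccc(cc1OCc1ccccc1)[C@@H]2CC(=O)C=C(O2)C(C)=C=O | intermediate
19 | (2S)-2-[3-(benzyloxy)-4-methoxyphenyl]-6-(2-methoxy-1,3-dimethyl-4-oxocyclobut-2-en-1-yl)-2,3-dihydro-4H-pyran-4-one (both epimers at the quaternary carbon) | COc1ccc(cc1OCc1ccccc1)[C@@H]2CC(=O)C=C(O2)C3(C)C(=O)C(C)=C3OC | intermediate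
20 | dienylketene: (S)-2-[3-(benzyloxy)-4-methoxyphenyl]-6-[(2E)-3-methoxy-4-methyl-5-oxopenta-2,4-dien-2-yl]-2,3-dihydro-4H-pyran-4-one (pyranonyl cis to the ketenyl carbon) | COc1ccc(cc1OCc1ccccc1)[C@@H]2CC(=O)C=C(O2)/C(C)=C(OC)\C(C)=C=O | intermediate
21 | (2S)-2-[3-(benzyloxy)-4-methoxyphenyl]-7-methoxy-6,8-dimethyl-2,3-dihydro-4aH-chromene-4,5-dione (C4a undefined, lost on enolisation) | COc1ccc(cc1OCc1ccccc1)[C@@H]2CC(=O)C3C(=O)C(C)=C(OC)C(C)=C3O2 | intermediate
22 | (S)-2-[3-(benzyloxy)-4-methoxyphenyl]-5-hydroxy-7-methoxy-6,8-dimethylchroman-4-one | COc1ccc(cc1OCc1ccccc1)[C@@H]2CC(=O)c3c(O)c(C)c(OC)c(C)c3O2 | intermediate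
23 | (S)-5-hydroxy-2-(3-hydroxy-4-methoxyphenyl)-7-methoxy-6,8-dimethylchroman-4-one | COc1ccc(cc1O)[C@@H]2CC(=O)c3c(O)c(C)c(OC)c(C)c3O2 | intermediate
24 | (S)-2-(5-hydroxy-7-methoxy-6,8-dimethyl-4-oxochroman-2-yl)-5-methoxycyclohexa-2,5-diene-1,4-dione | COC1=CC(=O)C([C@@H]2CC(=O)c3c(O)c(C)c(OC)c(C)c3O2)=CC1=O | target

## Step count and risks

Total step count: 11 (steps 1 and 2 prepare the small partners 3 and 5).
Longest linear sequence: 9 steps (6 → 24, steps 3–11).

**Risk 1, step 9.**
- The excited diazoketone may lose N2 to a free acylcarbene, in which a hydrogen of the neighbouring methyl group shifts faster than the ring carbon migrates.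
- The enone of ring C may enter a photocycloaddition with the excess alkyne.
- The disubstituted ketene may add the alkyne so slowly that it is lost by dimerisation or to traces of water.

The fallback sets out from acid chloride 16 and returns at 22. It moves the C8 methyl group out of the cascade. Compound 16 is treated with Me3SiCHN2 in MeCN/THF at 0 °C to give (S)-2-[3-(benzyloxy)-4-methoxyphenyl]-6-(2-diazoacetyl)-2,3-dihydro-4H-pyran-4-one F1. Its carbene has no β-hydrogen and its ketene is monosubstituted and more reactive. Irradiation and heating with 3 as in step 9 should give (S)-2-[3-(benzyloxy)-4-methoxyphenyl]-5-hydroxy-7-methoxy-6-methylchroman-4-one F2. N-Iodosuccinimide in DMF at 0 °C iodinates C8, the only free and most activated position of ring A, to give (S)-2-[3-(benzyloxy)-4-methoxyphenyl]-5-hydroxy-8-iodo-7-methoxy-6-methylchroman-4-one F3. A base-free Stille methylation (Me4Sn, PdCl2(PPh3)2, LiCl, DMF, 80 °C) then gives 22.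

**Risk 2, step 8.**
- Excess diazoethane may add as a 1,3-dipole across the C5=C6 bond, which is flanked by two acyl groups.
- Liberated HCl may protonate the product and replace N2 by chloride.
- Ring C may open if the medium turns basic.

The fallback sets out from 16 and returns at 17 without any diazoalkane. Stille acylation of 16 with tributyl(1-ethoxyvinyl)stannane (PdCl2(PPh3)2, toluene, 60 °C) gives (S)-2-[3-(benzyloxy)-4-methoxyphenyl]-6-(2-ethoxyacryloyl)-2,3-dihydro-4H-pyran-4-one F4. Hydrolysis of the enol ether (1 M HCl, THF, 0 °C) gives (S)-1-{2-[3-(benzyloxy)-4-methoxyphenyl]-4-oxo-3,4-dihydro-2H-pyran-6-yl}propane-1,2-dione F5. TsNHNH2 (1.0 equiv., MeOH/THF, 0 °C) condenses at the unconjugated, less hindered acetyl carbonyl to give the 2-(tosylhydrazone) of that dione F6. Bamford–Stevens-type loss of sulfinate with Et3N in CH2Cl2 at 0 °C, which is enough for an α-oxo tosylhydrazone, gives 17.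

**Risk 3, step 11.**
- Hydrogen abstraction from the electron-rich ring A phenol may compete with oxidation of ring B.
- The oxidation may run past the quinone stage.
- The product may tautomerise through loss of the activated C2–H on long contact with the aqueous medium.

The fallback sets out from 22 and returns at 24 with ring A masked during the oxidation. TBSOTf and 2,6-lutidine (CH2Cl2, 0 °C) give (S)-2-[3-(benzyloxy)-4-methoxyphenyl]-5-[(tert-butyldimethylsilyl)oxy]-7-methoxy-6,8-dimethylchroman-4-one F7. Hydrogenolysis (H2, Pd/C, EtOAc) gives (S)-5-[(tert-butyldimethylsilyl)oxy]-2-(3-hydroxy-4-methoxyphenyl)-7-methoxy-6,8-dimethylchroman-4-one F8, which carries a single free phenol. Its oxidation with (KSO3)2NO gives (S)-2-{5-[(tert-butyldimethylsilyl)oxy]-7-methoxy-6,8-dimethyl-4-oxochroman-2-yl}-5-methoxycyclohexa-2,5-diene-1,4-dione F9. HF·pyridine in THF at 0 °C, which the quinone tolerates, removes the labile peri-silyl group to give 24.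

Further compounds
F1 | step 9 | (S)-2-[3-(benzyloxy)-4-methoxyphenyl]-6-(2-diazoacetyl)-2,3-dihydro-4H-pyran-4-one | COc1ccc(cc1OCc1ccccc1)[C@@H]2CC(=O)C=C(O2)C(=O)C=[N+]=[N-]
F2 | step 9 | (S)-2-[3-(benzyloxy)-4-methoxyphenyl]-5-hydroxy-7-methoxy-6-methylchroman-4-one | COc1ccc(cc1OCc1ccccc1)[C@@H]2CC(=O)c3c(O)c(C)c(OC)cc3O2
F3 | step 9 | (S)-2-[3-(benzyloxy)-4-methoxyphenyl]-5-hydroxy-8-iodo-7-methoxy-6-methylchroman-4-one | COc1ccc(cc1OCc1ccccc1)[C@@H]2CC(=O)c3c(O)c(C)c(OC)c(I)c3O2
F4 | step 8 | (S)-2-[3-(benzyloxy)-4-methoxyphenyl]-6-(2-ethoxyacryloyl)-2,3-dihydro-4H-pyran-4-one | COc1ccc(cc1OCc1ccccc1)[C@@H]2CC(=O)C=C(O2)C(=O)C(=C)OCC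
F5 | step 8 | (S)-1-{2-[3-(benzyloxy)-4-methoxyphenyl]-4-oxo-3,4-dihydro-2H-pyran-6-yl}propane-1,2-dione | COc1ccc(cc1OCc1ccccc1)[C@@H]2CC(=O)C=C(O2)C(=O)C(C)=O
F6 | step 8 | 2-(tosylhydrazone) of (S)-1-{2-[3-(benzyloxy)-4-methoxyphenyl]-4-oxo-3,4-dihydro-2H-pyran-6-yl}propane-1,2-dione | COc1ccc(cc1OCc1ccccc1)[C@@H]2CC(=O)C=C(O2)C(=O)C(C)=NNS(=O)(=O)c1ccc(C)cc1
F7 | step 11 | (S)-2-[3-(benzyloxy)-4-methoxyphenyl]-5-[(tert-butyldimethylsilyl)oxy]-7-methoxy-6,8-dimethylchroman-4-one | COc1ccc(cc1OCc1ccccc1)[C@@H]2CC(=O)c3c(O[Si](C)(C)C(C)(C)C)c(C)c(OC)c(C)c3O2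
F8 | step 11 | (S)-5-[(tert-butyldimethylsilyl)oxy]-2-(3-hydroxy-4-methoxyphenyl)-7-methoxy-6,8-dimethylchroman-4-one | COc1ccc(cc1O)[C@@H]2CC(=O)c3c(O[Si](C)(C)C(C)(C)C)c(C)c(OC)c(C)c3O2
F9 | step 11 | (S)-2-{5-[(tert-butyldimethylsilyl)oxy]-7-methoxy-6,8-dimethyl-4-oxochroman-2-yl}-5-methoxycyclohexa-2,5-diene-1,4-dione | COC1=CC(=O)C([C@@H]2CC(=O)c3c(O[Si](C)(C)C(C)(C)C)c(C)c(OC)c(C)c3O2)=CC1=O
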